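Don't judge a flask's end by how its last reading looks. The grey run, nearly zeta's recipe, still holds 17.6 % of its electrophile at 48.0 h, and that says little about 6.0 d.

the same everywhere: electrophile 0.50 M
- grey: nucleophile 3 equiv; free base 0.30 equiv; protic impurity 6.7 mM; run made earlier
- red: nucleophile 6 equiv; free base 0.30 equiv; protic impurity 10 mM; run made earlier
- zeta: nucleophile 3.00 equiv; free base 0.300 equiv; protic impurity 10.0 mM; time 6.0 d
- epsilon: nucleophile 3.00 equiv; free base 0.600 equiv; protic impurity 10.0 mM; time 6.0 d

- grey (time / h: electrophile / %, target / %): 5.00: 80.5, 20.6; 12.0: 59.9, 35.8; 25.0: 38.7, 49.7; 40.0: 23.3, 60.3; 48.0: 17.6, 63.7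
- red (time / h: electrophile / %, target / %): 5.00: 66.1, 34.1; 12.0: 36.4, 59.3; 25.0: 13.6, 76.6; 40.0: 5.0, 83.7; 48.0: 2.8, 84.8

(readings scatter by 1 percentage point)

- no earlier run changes the charge of free base; that part of a forecast is a guess

- part of the electrophile that has reacted at the end, zeta
- part of the electrophile that has reacted at the end, epsilon
- what raising the equivalents of free base from its lowest to its highest value here does to the part of the electrophile that has reacted (changes below 5 percentage points count as none) (it rises / it falls / no change)

So count turnovers. Let τ be the electrophile's pseudo-first-order half-life, read from grey's last reading: 19.2 h. The turnover count n, the run time divided by τ, is then 7.52 for zeta. Grey and zeta differ in protic impurity, 6.7 mM against 10.0 mM, which I take as minor. By my count they end apart because zeta gets more half-lives, 7.52 against 2.51 for grey at its last reading. By my count zeta keeps 0.545 % of its electrophile. The red run, with twice the nucleophile, decays about twice as fast, though its impurity differs too, so I let τ go inversely with nucleophile molarity. No earlier run changes the free base, so giving epsilon the same n is a guess.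

The forecast gives 99 % for zeta, 99.5 % for epsilon and no change for the trend, on the ground that “A rate change would barely show near full conversion unless base strongly inhibits”. My count leaves less in zeta than its figure does, 0.545 % against 1.00 %.

The flask gives 99.0 % for zeta and 99.1 % for epsilon, a change of 0.12 percentage points, so the trend is no change; zeta keeps 1.0 %, more than the 0.545 % that n gave.

    electrophile + nucleophile → acid set free + target (k = 0.0300 M⁻¹ h⁻¹)
    nucleophile + acid set free ⇌ protonated nucleophile, settled at all times (K = 490 M⁻¹)
    acid set free + free base ⇌ salt of the base (K = 2300 M⁻¹, k = 6.60 M⁻¹ h⁻¹)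
    crystals ⇌ acid set free, rate k4*(cs4 - [acid set free]) while solid is left; crystals form when [acid set free] > cs4 (solubility = 32.0 mM, k = 8.10 h⁻¹)
    electrophile + target → side product (k = 0.0230 M⁻¹ h⁻¹)
    protic impurity + free base → quenched reagent (k = 0.740 M⁻¹ h⁻¹)

In epsilon at 6.00 d, the step to target gives the electrophile a half-life of 1.3 d, longer than grey's τ but shorter than the 6.0 d of the run. In epsilon that step has 71 % of its turnover behind it by 1.20 d. The neighbour of epsilon at 0.12 M of electrophile has its nucleophile diluted in proportion, so n falls to 1.80, which keeps 28.7 %. That flask holds 27.2 % of its electrophile at 6.00 d.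

(All runs were computed on assumed constants; noise was put on by code.)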